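**Strategy.** The 14-membered carbocycle (cembrane numbering C1–C14) is disconnected at C8–C9. C8 (Me, OOH, allylic to C6=C7) is the ene product of a C7=C8 alkene, so it is carried as the CCl2 terminus of a 1,1-dichloroalkene; C9 is the unfunctionalised CH2 at the end of a 1,3-diene. Hydroboration at C9 and trans-selective intramolecular B-alkyl Suzuki–Miyaura coupling close the ring as a (7Z)-chloroalkene. The chloride masks this alkene during double Shi epoxidation, is then exchanged for the C19 methyl, and epoxide-opening lactonisation builds the δ-lactone (C3/C4). A singlet-oxygen ene reaction finally sets C8–OOH and C6=C7.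

Key step: step 7

Remark: cembrane numbering is used for ring compounds (C1 bears C15(C17)–C16; lactone O on C3; OH and Me-18 on C4; Me-19 on C8; C11–C12 epoxide with Me-20 on C12); the Tol-BINAP antipode in step 6 and the L-series Shi ketone in step 8 are assumed to be chosen so as to give the configurations drawn.

Step 1
Reactants: 1 pent-4-yn-1-ol
Product: 2 pent-4-ynal
Conditions: TEMPO (cat.), PhI(OAc)2, CH2Cl2, rt
Reagents that add atoms: none
Why: Oxoammonium (TEMPO/PhI(OAc)2) oxidation of a primary alcohol should stop at the aldehyde and leave the terminal alkyne untouched; no stereocentre is formed.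

Step 2
Reactants: 2 pent-4-ynal
Product: 3 6,6-dichlorohex-5-en-1-yne
Conditions: PPh3, BrCCl3, MeCN, 0 °C→rt
Reagents that add atoms: bromotrichloromethane BrC(Cl)(Cl)Cl
Why: Ramirez-type gem-dichloro-olefination, in which the ylide Ph3P=CCl2 formed from PPh3 and BrCCl3 undergoes a Wittig reaction with the aldehyde to create C7=C8 with both chlorides on C8 (no stereochemistry).

Step 3
Reactants: 3 6,6-dichlorohex-5-en-1-yne; 4 methyl (E)-4-bromobut-2-enoate
Product: 6 methyl (2E,5E)-10,10-dichloro-6-methyldeca-2,5,9-trienoate, via alkenylalane 5 (not isolated)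
Conditions: Me3Al, Cp2ZrCl2 (cat.), CH2Cl2, 0 °C→rt; then 4, Pd(PPh3)4 (cat.), THF, 0 °C→rt
Reagents that add atoms: trimethylaluminium C[Al](C)C
Why: Negishi zirconium-catalysed syn-carboalumination places the methyl group (C18) on the internal and aluminium on the terminal alkyne carbon, fixing the 5E geometry, and Pd-catalysed allyl–alkenyl coupling of 5 at the CH2 terminus of bromide 4 should proceed with retention and keep the conjugated 2E enoate.

Step 4
Reactants: 7 but-3-yn-1-ol
Product: 9 (3E)-3-methylhexa-3,5-dien-1-ol, via alkenylalane alkoxide 8 (not isolated)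
Conditions: Me3Al, Cp2ZrCl2 (cat.), CH2Cl2, 0 °C→rt; then vinyl bromide, ZnCl2, Pd(PPh3)4 (cat.), THF, rt
Reagents that add atoms: trimethylaluminium C[Al](C)C; vinyl bromide C=CBr
Why: The same Negishi carboalumination (the alcohol is carried as its aluminium alkoxide) followed by Pd-catalysed alkenyl–alkenyl cross-coupling with retention should give the E-trisubstituted alkene of the diene (future C11=C12 with C20).

Step 5
Reactants: 9 (3E)-3-methylhexa-3,5-dien-1-ol
Product: 10 (3E)-6-bromo-4-methylhexa-1,3-diene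
Conditions: CBr4, PPh3, CH2Cl2, 0 °C
Reagents that add atoms: carbon tetrabromide BrC(Br)(Br)Br
Why: Appel reaction, an SN2 displacement of the activated primary alcohol by bromide under neutral conditions that should spare the diene.

Step 6
Reactants: 10 (3E)-6-bromo-4-methylhexa-1,3-diene; 6 methyl (2E,5E)-10,10-dichloro-6-methyldeca-2,5,9-trienoate
Product: 13 methyl (3R,5E)-10,10-dichloro-6-methyl-3-[(3E)-3-methylhexa-3,5-dien-1-yl]deca-5,9-dienoate, via Grignard reagent 11 (not isolated), via magnesium enolate 12 (not isolated)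
Conditions: Mg, Et2O, rt; then CuI (cat.), Tol-BINAP (cat., antipode giving 3R), 6, t-BuOMe, −40 °C; aq. NH4Cl
Reagents that add atoms: none
Why: Copper/Tol-BINAP-catalysed asymmetric conjugate addition of a Grignard reagent to an (E)-enoate, in which the chiral cuprate adds to one face of C1 (3R, fixed by the ligand antipode) and 1,4-addition at −40 °C should outrun deprotonation of the doubly allylic γ-CH2.

Step 7
Reactants: 13 methyl (3R,5E)-10,10-dichloro-6-methyl-3-[(3E)-3-methylhexa-3,5-dien-1-yl]deca-5,9-dienoate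
Product: 15 methyl 2-[(1R,3E,7Z,11E)-8-chloro-4,12-dimethylcyclotetradeca-3,7,11-trien-1-yl]acetate, via alkyl-9-BBN borane 14 (not isolated)
Conditions: 9-BBN, THF, 0 °C→rt; then slow addition to Pd2(dba)3 (cat.), Xantphos (cat.), K3PO4, THF/H2O, 65 °C, about 1 mM
Reagents that add atoms: none
Why: 9-BBN should add only to the monosubstituted C9=C10 terminus of the diene (all other alkenes are trisubstituted or chlorinated) to give primary borane 14; zerovalent palladium then inserts into the C–Cl bond trans to the chain, the base-activated B-alkyl group is transmetalated and reductive elimination joins C9 to C8. The closest known reaction types are the trans-selective B-alkyl Suzuki–Miyaura monocoupling of 1,1-dichloro-1-alkenes and B-alkyl Suzuki macrocyclisation. The 14-membered carbocycle is closed by intramolecular C(sp3)–C(sp2) cross-coupling that leaves C7=C8 endocyclic. No stereocentre is formed; the alkene geometry is set by stereoretentive coupling at the less hindered trans chloride, which puts C9 trans to C6 (7Z chloride, the geometry of the later 7E methyl alkene). The step needs mono- over double coupling and ring closure over oligomerisation: the remaining cis C–Cl bond inserts much more slowly, slow addition at high dilution favours the intramolecular path, and the wide-bite-angle Xantphos favours reductive elimination over β-hydride elimination.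

Step 8
Reactants: 15 methyl 2-[(1R,3E,7Z,11E)-8-chloro-4,12-dimethylcyclotetradeca-3,7,11-trien-1-yl]acetate
Product: 16 methyl 2-[(1R,3S,4S,7Z,11S,12S)-8-chloro-3,4:11,12-diepoxy-4,12-dimethylcyclotetradec-7-en-1-yl]acetate
Conditions: ent-Shi ketone (L-series, from L-sorbose), Oxone (2KHSO5·KHSO4·K2SO4), K2CO3, Bu4NHSO4, MeCN/CH2(OMe)2/aq. Na2B4O7 buffer (pH 10.5), 0 °C
Reagents that add atoms: potassium peroxymonosulfate [K+].[O-]S(=O)(=O)OO
Why: Shi asymmetric epoxidation, in which the dioxirane of the L-series ketone transfers oxygen to each (E)-trisubstituted alkene through the spiro transition state on the face that gives the S,S-epoxide, so C3, C4, C11 and C12 are set by the catalyst while the electron-poor chloroalkene should not react.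

Step 9
Reactants: 16 methyl 2-[(1R,3S,4S,7Z,11S,12S)-8-chloro-3,4:11,12-diepoxy-4,12-dimethylcyclotetradec-7-en-1-yl]acetate
Product: 17 methyl 2-[(1R,3S,4S,7E,11S,12S)-3,4:11,12-diepoxy-4,8,12-trimethylcyclotetradec-7-en-1-yl]acetate
Conditions: trimethylboroxine, Pd(OAc)2 (cat.), SPhos (cat.), K3PO4 (anhydrous), dioxane, 80 °C
Reagents that add atoms: trimethylboroxine CB1OB(C)OB(C)O1
Why: Suzuki–Miyaura methylation of an alkenyl chloride proceeds with retention, so the (7Z)-chloride should become the (7E)-C7=C8 alkene bearing C19, and anhydrous phosphate should leave epoxides and ester intact.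

Step 10
Reactants: 17 methyl 2-[(1R,3S,4S,7E,11S,12S)-3,4:11,12-diepoxy-4,8,12-trimethylcyclotetradec-7-en-1-yl]acetate
Product: 19 (1R,3R,4S,7E,11S,12S)-11,12-epoxy-4-hydroxy-17-norcembr-7-en-16,3-olide, via epoxy acid 18 (not isolated)
Conditions: LiOH·H2O, THF/MeOH/H2O, 0 °C→rt; AcOH to pH 5; then PhMe, 40 °C
Reagents that add atoms: lithium hydroxide [Li+].[OH-]
Why: Saponification followed by intramolecular SN2 opening of the 3,4-epoxide by the C16 carboxyl group (6-exo-tet at the secondary C3, inversion 3S→3R, C4 retained as the tertiary alcohol) should build the δ-lactone, the six-membered transition state at a secondary carbon being favoured over seven-membered attack at C4 or C12.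

Step 11
Reactants: 19 (1R,3R,4S,7E,11S,12S)-11,12-epoxy-4-hydroxy-17-norcembr-7-en-16,3-olide
Product: 21 (1R,3R,4S,7E,11S,12S,15S)-11,12-epoxy-4-hydroxycembr-7-en-16,3-olide, via dilithio enolate 20 (not isolated)
Conditions: LiN(iPr)2 (2.3 equiv), THF, −78 °C; MeI, −78→−40 °C; aq. NH4Cl
Reagents that add atoms: iodomethane CI
Why: Lactone enolate alkylation, in which the enolate (the C4 lithium alkoxide is a spectator) should be methylated anti to the C1–C14 bond on the face away from the macrocyclic bridge, giving the all-equatorial 15S epimer, which is also the thermodynamic one.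

Step 12
Reactants: 21 (1R,3R,4S,7E,11S,12S,15S)-11,12-epoxy-4-hydroxycembr-7-en-16,3-olide
Product: 22 (1R,3R,4S,6E,8S,11S,12S,15S)-11,12-epoxy-8-hydroperoxy-4-hydroxycembr-6-en-16,3-olide (target)
Conditions: O2, visible light, tetraphenylporphyrin (cat.), CH2Cl2, −20 °C; no reductive work-up
Reagents that add atoms: dioxygen O=O
Why: Schenck ene reaction, in which singlet oxygen adds suprafacially to C8 while abstracting an allylic hydrogen from C6 (cis effect, disubstituted side of the alkene), which should shift the alkene to C6=C7 (E) and give the tertiary hydroperoxide, 8S arising from attack on the exposed outer face of the macrocyclic alkene.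

**Compound list**

1 | pent-4-yn-1-ol | C#CCCCO | starting material
2 | pent-4-ynal | C#CCCC=O | intermediate
3 | 6,6-dichlorohex-5-en-1-yne | C#CCCC=C(Cl)Cl | intermediate
4 | methyl (E)-4-bromobut-2-enoate | COC(=O)/C=C/CBr | starting material
5 | [(1E)-6,6-dichloro-2-methylhexa-1,5-dien-1-yl]dimethylalane (formed in situ) | C[Al](C)/C=C(\C)CCC=C(Cl)Cl | intermediate
6 | methyl (2E,5E)-10,10-dichloro-6-methyldeca-2,5,9-trienoate | COC(=O)/C=C/C/C=C(C)/CCC=C(Cl)Cl | intermediate
7 | but-3-yn-1-ol | C#CCCO | starting material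
8 | dimethylaluminium (3E)-4-(dimethylalumanyl)-3-methylbut-3-en-1-olate (formed in situ) | C[Al](C)/C=C(\C)CCO[Al](C)C | intermediate
9 | (3E)-3-methylhexa-3,5-dien-1-ol | OCC/C(C)=C/C=C | intermediate
10 | (3E)-6-bromo-4-methylhexa-1,3-diene | BrCC/C(C)=C/C=C | intermediate
11 | [(3E)-3-methylhexa-3,5-dien-1-yl]magnesium bromide (formed in situ) | Br[Mg]CC/C(C)=C/C=C | intermediate
12 | bromomagnesium enolate of 13 (formed in situ) | COC(O[Mg]Br)=C[C@H](CC/C(C)=C/C=C)C/C=C(C)/CCC=C(Cl)Cl | intermediate
13 | methyl (3R,5E)-10,10-dichloro-6-methyl-3-[(3E)-3-methylhexa-3,5-dien-1-yl]deca-5,9-dienoate | COC(=O)C[C@H](CC/C(C)=C/C=C)C/C=C(C)/CCC=C(Cl)Cl | intermediate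
14 | methyl (3R,5E)-3-[(3E)-6-(9-borabicyclo[3.3.1]nonan-9-yl)-3-methylhex-3-en-1-yl]-10,10-dichloro-6-methyldeca-5,9-dienoate (formed in situ) | COC(=O)C[C@H](CC/C(C)=C/CCB1C2CCCC1CCC2)C/C=C(C)/CCC=C(Cl)Cl | intermediate
15 | methyl 2-[(1R,3E,7Z,11E)-8-chloro-4,12-dimethylcyclotetradeca-3,7,11-trien-1-yl]acetate | COC(=O)C[C@H]1C/C=C(C)/CC/C=C(Cl)/CC/C=C(C)/CC1 | intermediate
16 | methyl 2-[(1R,3S,4S,7Z,11S,12S)-8-chloro-3,4:11,12-diepoxy-4,12-dimethylcyclotetradec-7-en-1-yl]acetate | COC(=O)C[C@H]1C[C@@H]2O[C@@]2(C)CC/C=C(Cl)/CC[C@@H]2O[C@@]2(C)CC1 | intermediate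
17 | methyl 2-[(1R,3S,4S,7E,11S,12S)-3,4:11,12-diepoxy-4,8,12-trimethylcyclotetradec-7-en-1-yl]acetate | COC(=O)C[C@H]1C[C@@H]2O[C@@]2(C)CC/C=C(C)/CC[C@@H]2O[C@@]2(C)CC1 | intermediate
18 | 2-[(1R,3S,4S,7E,11S,12S)-3,4:11,12-diepoxy-4,8,12-trimethylcyclotetradec-7-en-1-yl]acetic acid (formed in situ) | OC(=O)C[C@H]1C[C@@H]2O[C@@]2(C)CC/C=C(C)/CC[C@@H]2O[C@@]2(C)CC1 | intermediate
19 | (1R,3R,4S,7E,11S,12S)-11,12-epoxy-4-hydroxy-17-norcembr-7-en-16,3-olide | C1C(=O)O[C@@H]2C[C@H]1CC[C@]1(C)O[C@H]1CC/C(C)=C/CC[C@]2(C)O | intermediate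
20 | dilithium enolate-alkoxide of 19 (formed in situ) | C1=C(O[Li])O[C@@H]2C[C@H]1CC[C@]1(C)O[C@H]1CC/C(C)=C/CC[C@]2(C)O[Li] | intermediate
21 | (1R,3R,4S,7E,11S,12S,15S)-11,12-epoxy-4-hydroxycembr-7-en-16,3-olide | C[C@@H]1C(=O)O[C@@H]2C[C@H]1CC[C@]1(C)O[C@H]1CC/C(C)=C/CC[C@]2(C)O | intermediate
22 | (1R,3R,4S,6E,8S,11S,12S,15S)-11,12-epoxy-8-hydroperoxy-4-hydroxycembr-6-en-16,3-olide | C[C@@H]1C(=O)O[C@@H]2C[C@H]1CC[C@]1(C)O[C@H]1CC[C@](C)(OO)/C=C/C[C@]2(C)O | target

**Step count.** Total: 12 steps. Longest linear sequence: 10 steps (steps 1–3 and 6–12); steps 4–5 form the second branch.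

**Steps most likely to fail**

Step 12. Hydrogen abstraction from the C19 methyl group (giving a secondary hydroperoxide with an exocyclic alkene) may compete with abstraction from C6, and singlet oxygen may attack the wrong face of the 7,8-alkene. The fallback sets out from 21 and returns at 22. Ionic bromo-hydroperoxidation (1,3-dibromo-5,5-dimethylhydantoin, anhydrous H2O2, Et2O, −40 °C) should place OOH on the tertiary C8 and bromine on C7 by anti addition, giving (1R,3R,4S,7R,8S,11S,12S,15S)-7-bromo-11,12-epoxy-8-hydroperoxy-4-hydroxycembran-16,3-olide F7. Masking the hydroperoxide with 2-methoxypropene/PPTS (to prevent dioxetane formation) should give the 8-[(2-methoxypropan-2-yl)peroxy] bromide F8. DBU should then remove HBr, only C6 carrying a β-hydrogen, to give (1R,3R,4S,6E,8S,11S,12S,15S)-11,12-epoxy-4-hydroxy-8-[(2-methoxypropan-2-yl)peroxy]cembr-6-en-16,3-olide F9. AcOH/THF/H2O should release 22. Regiochemistry is then fixed by Markovnikov addition, and the C8 configuration follows from the face of bromonium formation.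

Step 8. The facial selectivity of the two epoxidations may be governed by the conformation of the macrocycle and not by the ketone catalyst. The fallback sets out from 13 and returns at 16. Hydroboration–oxidation (9-BBN; NaOH, H2O2) should give methyl (3R,5E)-10,10-dichloro-3-[(3E)-6-hydroxy-3-methylhex-3-en-1-yl]-6-methyldeca-5,9-dienoate F3. Shi epoxidation with the L-series ketone on this open chain, where catalyst control is reliable, should give the (3S,4S,11S,12S)-diepoxy alcohol F4. I2/PPh3/imidazole should give the diepoxy iodide F5, and zinc insertion (Zn, LiCl, THF) the alkylzinc iodide F6. Trans-selective Negishi monoalkylation of the dichloroalkene (PdCl2(DPEphos), slow addition, high dilution) should then close the ring to 16.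

Step 7. Oligomerisation, β-hydride elimination or protodeboronation of the alkylborane may outrun ring closure, or oxidative addition into the C–Cl bond may be too slow. The fallback sets out from 13 and returns at 15. Hydroboration followed by iodinolysis (9-BBN; I2, NaOMe) should give the primary iodide methyl (3R,5E)-10,10-dichloro-3-[(3E)-6-iodo-3-methylhex-3-en-1-yl]-6-methyldeca-5,9-dienoate F1. Zinc insertion (Zn, LiCl, THF) should give the alkylzinc iodide F2. PdCl2(DPEphos)-catalysed trans-selective Negishi monoalkylation of the 1,1-dichloroalkene under slow addition should close the same C8–C9 bond to give 15.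

**Further compounds**

F1 | step 7 | methyl (3R,5E)-10,10-dichloro-3-[(3E)-6-iodo-3-methylhex-3-en-1-yl]-6-methyldeca-5,9-dienoate | COC(=O)C[C@H](CC/C(C)=C/CCI)C/C=C(C)/CCC=C(Cl)Cl
F2 | step 7 | alkylzinc iodide from F1 | COC(=O)C[C@H](CC/C(C)=C/CC[Zn]I)C/C=C(C)/CCC=C(Cl)Cl
F3 | step 8 | methyl (3R,5E)-10,10-dichloro-3-[(3E)-6-hydroxy-3-methylhex-3-en-1-yl]-6-methyldeca-5,9-dienoate | COC(=O)C[C@H](CC/C(C)=C/CCO)C/C=C(C)/CCC=C(Cl)Cl
F4 | step 8 | methyl (3R)-4-[(2S,3S)-3-(4,4-dichlorobut-3-en-1-yl)-3-methyloxiran-2-yl]-3-{2-[(2S,3S)-3-(2-hydroxyethyl)-2-methyloxiran-2-yl]ethyl}butanoate | COC(=O)C[C@H](CC[C@]1(C)O[C@H]1CCO)C[C@@H]1O[C@@]1(C)CCC=C(Cl)Cl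
F5 | step 8 | methyl (3R)-4-[(2S,3S)-3-(4,4-dichlorobut-3-en-1-yl)-3-methyloxiran-2-yl]-3-{2-[(2S,3S)-3-(2-iodoethyl)-2-methyloxiran-2-yl]ethyl}butanoate | COC(=O)C[C@H](CC[C@]1(C)O[C@H]1CCI)C[C@@H]1O[C@@]1(C)CCC=C(Cl)Cl
F6 | step 8 | alkylzinc iodide from F5 | COC(=O)C[C@H](CC[C@]1(C)O[C@H]1CC[Zn]I)C[C@@H]1O[C@@]1(C)CCC=C(Cl)Cl
F7 | step 12 | (1R,3R,4S,7R,8S,11S,12S,15S)-7-bromo-11,12-epoxy-8-hydroperoxy-4-hydroxycembran-16,3-olide | C[C@@H]1C(=O)O[C@@H]2C[C@H]1CC[C@]1(C)O[C@H]1CC[C@](C)(OO)[C@H](Br)CC[C@]2(C)O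
F8 | step 12 | (1R,3R,4S,7R,8S,11S,12S,15S)-7-bromo-11,12-epoxy-4-hydroxy-8-[(2-methoxypropan-2-yl)peroxy]cembran-16,3-olide | C[C@@H]1C(=O)O[C@@H]2C[C@H]1CC[C@]1(C)O[C@H]1CC[C@](C)(OOC(C)(C)OC)[C@H](Br)CC[C@]2(C)O
F9 | step 12 | (1R,3R,4S,6E,8S,11S,12S,15S)-11,12-epoxy-4-hydroxy-8-[(2-methoxypropan-2-yl)peroxy]cembr-6-en-16,3-olide | C[C@@H]1C(=O)O[C@@H]2C[C@H]1CC[C@]1(C)O[C@H]1CC[C@](C)(OOC(C)(C)OC)/C=C/C[C@]2(C)O
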